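The numbers of this flask stand for no real mixture; the flask was simulated.

At early times c(starting material) stays near its charge, and you can count the flask's turnovers with one number.

    starting material + reagent + target → 2 target (k1 = 1900 L² mol⁻² h⁻¹)
    starting material + reagent → target (k2 = 0.078 L mol⁻¹ h⁻¹)
    starting material + target → side product (k3 = 16 L mol⁻¹ h⁻¹)
    2 starting material → self-condensation product (k4 = 0.0050 L mol⁻¹ h⁻¹)

common to all: reagent 10.0 mM; time 30 h

| charge | starting material |
|---|---|
| spring | 5.0 mM |
| autumn | 10 mM |
| noon | 20 mM |
| midnight | 40 mM |
| dawn | 80 mM |

- a species is counted by the starting material in it: one side product or self-condensation product counts as two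
- two of one species on the left: rate k times its square, two consumed each time
- "hardly changes" means that all values lie within two and a half points (for a concentration: within two and a half percent of the largest)
- run time (spring): 30 h

* [target] at the end for spring, autumn, noon, midnight, dawn, in this order
* how the row runs (falls all the way / hardly changes / rises all the way / falls, then rises / rises, then falls)

The autocatalytic step makes target and the side step eats it, and both rates carry c(starting material). So charge and hours enter only as their product. Multiply that product by the autocatalytic constant times charged c(reagent), minus the side-step constant, 3.00 L mol⁻¹ h⁻¹. The result is the net turnover number n, the count of e-fold growths of target that the run holds at charged concentrations. Spring has n = 0.450, and dawn has 7.20.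

The uncatalysed step supplies a seed level of 0.260 mM, and target then follows the seed level times (exp(n) minus one). For spring that gives 0.148 mM.

There is a brake. The autocatalytic step by itself outruns the side step while c(reagent) stays above the ratio of the side-step constant to the autocatalytic constant, 8.42 mM, which covers the first 1.58 mM of reagent spent, and the uncatalysed step adds target on top of that. By my reckoning, one net turnover spends 1.44 mM, a little less than that. So by this reckoning a run with n near one has about used that margin.

Spring and autumn, at 0.900, stand below one. Noon, midnight and dawn stand above it, at 1.80, 3.60 and 7.20. Held against one, the two ends of the row give me a row that rises, then falls. Was one number enough? The number holds reagent at its charge, and near one that is off by my 1.44 mM, so it reads the two ends of the row and not the turn or the height of the top.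

The forecast gives 0.14 mM, 0.29 mM, 0.41 mM, 0.14 mM and 0.046 mM, so rises, then falls, with “about 1.6 mM of reagent is spent before target starts to decline”.

The simulation gives 0.137 mM, 0.293 mM, 0.416 mM, 0.133 mM and 0.0460 mM, so rises, then falls, with spring against my 0.148 mM.

Spring, at n = 0.450, ends with target made 1.50 times faster than it is used up, and with 97% of its reagent left, which is 9.71 mM, more than the ratio of 8.42 mM. Midnight, at n = 3.60, ends with 55% of its reagent left, which is 5.46 mM, less than that ratio, and with target at 0.133 mM, and the row turns at a charge of 18 mM, where n is 1.64.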